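## Retrosynthetic overview

1. Target 21 comes from aldehyde 20 by C=O reduction. Aldehyde 20 comes from the acyclic bromoalkene–alkenol 19 by a 6-exo redox-relay Heck cyclisation that forms the C2–C3 bond of the cyclohexane. Ring numbering: C1 = quaternary carbon, C2 = CH with the side chain, C3 = C=CMe2, C6 = CH–CH3.
2. Enabling feature: C2 is an sp3 CH bonded directly to the sp2 ring carbon C3 of the exocyclic tetrasubstituted C3=CMe2 double bond. Its side chain ends in a primary OH three carbons away, and the quaternary C1 on its other side bears no hydrogen. An alkenylpalladium can therefore add to a C2=CH alkene and migrate only outwards to the carbinol.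
3. Compound 19 comes from isofraxidin 17 and neopentyl alcohol 16 (Mitsunobu). Alcohol 16 comes from a Wittig reaction on aldehyde 12. The quaternary C1 comes from a copper-catalysed desymmetrisation of the prochiral diol 10.
4. Diol 10 comes from malonate 9, made by B-alkyl Suzuki–Miyaura coupling of 5 with Me2C=CBr2 (7), which brings in C3 and the isopropylidene group. Compound 5 comes from a stereoretentive rhodium allylic alkylation with carbonate 2, which sets C6.
5. Ring order: both coumarin rings are bought with 17. The cyclohexane is the only ring made and is closed last, in step 12.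

Key step: step 12

Remark: the induction in step 6 is expected by analogy with simpler 2-alkyl-2-methylpropane-1,3-diols. The step uses whichever enantiomer of the bis(oxazoline) ligand delivers 11.

## Route

Step 1
Reactants: 1 (R)-but-3-en-2-ol
Product: 2 (R)-but-3-en-2-yl methyl carbonate
Conditions: ClCO2Me, pyridine, CH2Cl2, 0 °C to rt
Reagents that add atoms: methyl chloroformate, COC(=O)Cl
Why: O-acylation with a chloroformate (carbonate formation) leaves the C–O bond of the stereocentre untouched, so the (R) configuration is kept.

Step 2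
Reactants: 2 (R)-but-3-en-2-yl methyl carbonate; 3 dimethyl 2-methylmalonate
Product: 5 dimethyl 2-[(R)-but-3-en-2-yl]-2-methylmalonate, via sodium enolate 4 (not isolated)
Conditions: 3, NaH, THF, 0 °C; then 2, RhCl(PPh3)3 (5 mol %), P(OMe)3 (20 mol %), THF, 30 °C
Reagents that add atoms: sodium hydride, [Na+].[H-] (its sodium is found only in 4)
Why: In this rhodium-catalysed stereospecific allylic alkylation (Tsuji–Trost type) the secondary carbonate ionises to a configurationally stable enyl (σ+π) rhodium species, so double inversion should deliver the malonate at the substituted terminus with net retention and set the future ring C6 as (R).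

Step 3
Reactants: 6 acetone
Product: 7 1,1-dibromo-2-methylprop-1-ene
Conditions: CBr4, PPh3 (2 equiv), CH2Cl2, 0 °C to reflux
Reagents that add atoms: carbon tetrabromide, BrC(Br)(Br)Br
Why: In the Ramirez dibromoolefination (first half of the Corey–Fuchs sequence) the ylide Ph3P=CBr2 is made in the flask and olefinates the ketone in a Wittig reaction.

Step 4
Reactants: 5 dimethyl 2-[(R)-but-3-en-2-yl]-2-methylmalonate; 7 1,1-dibromo-2-methylprop-1-ene
Product: 9 dimethyl 2-[(R)-5-bromo-6-methylhept-5-en-2-yl]-2-methylmalonate, via B-alkyl-9-BBN adduct 8 (not isolated)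
Conditions: 9-BBN-H, THF, 0 °C to rt; then 7 (2 equiv), Pd(dppf)Cl2 (5 mol %), Cs2CO3, H2O, DMF, 40 °C
Reagents that add atoms: 9-borabicyclo[3.3.1]nonane, [H]B1C2CCCC1CCC2 (its boron is found only in 8; 9 keeps one hydrogen of it)
Why: Anti-Markovnikov hydroboration and B-alkyl Suzuki–Miyaura coupling should stop after one exchange, because the two C–Br bonds of 7 are equivalent, 7 is in excess and has no vinylic hydrogen to lose as HBr, and the C–Br bond left in 9 is tetrasubstituted and much slower in oxidative addition.

Step 5
Reactants: 9 dimethyl 2-[(R)-5-bromo-6-methylhept-5-en-2-yl]-2-methylmalonate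
Product: 10 2-[(R)-5-bromo-6-methylhept-5-en-2-yl]-2-methylpropane-1,3-diol
Conditions: LiAlH4, THF, 0 °C to rt
Reagents that add atoms: none
Why: Hydride reduction of both esters of a non-enolisable malonate should give the prochiral diol, and a fully substituted alkenyl bromide is inert to LiAlH4 at or below room temperature.

Step 6
Reactants: 10 2-[(R)-5-bromo-6-methylhept-5-en-2-yl]-2-methylpropane-1,3-diol
Product: 11 (R)-2-[(R)-5-bromo-6-methylhept-5-en-2-yl]-3-hydroxy-2-methylpropyl benzoate
Conditions: BzCl (1.0 equiv), CuCl2 (10 mol %), 2,2'-(propane-2,2-diyl)bis(4-phenyl-4,5-dihydrooxazole) (11 mol %, enantiomer giving 11), Et3N, CH2Cl2, −40 to 0 °C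
Reagents that add atoms: benzoyl chloride, O=C(Cl)c1ccccc1
Why: In this catalytic desymmetrising monobenzoylation of a 2,2-disubstituted propane-1,3-diol the diol chelates the chiral divalent copper bis(oxazoline) complex, which distinguishes the methyl group from the branched alkyl group, acylates one diastereotopic hydroxymethyl group and thereby sets the quaternary stereocentre (future ring C1).

Step 7
Reactants: 11 (R)-2-[(R)-5-bromo-6-methylhept-5-en-2-yl]-3-hydroxy-2-methylpropyl benzoate
Product: 12 (S)-2-[(R)-5-bromo-6-methylhept-5-en-2-yl]-2-methyl-3-oxopropyl benzoate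
Conditions: Dess–Martin periodinane, CH2Cl2, 0 °C to rt, directly after step 6
Reagents that add atoms: none
Why: A neutral Dess–Martin oxidation run at once forestalls 1,3-benzoyl migration that would scramble C1, and the aldehyde has no α-hydrogen, so neither epimerisation nor β-elimination of benzoate can follow (the descriptor changes only by priority).

Step 8
Reactants: 12 (S)-2-[(R)-5-bromo-6-methylhept-5-en-2-yl]-2-methyl-3-oxopropyl benzoate; 13 [3-(tert-butyldimethylsilyloxy)propyl]triphenylphosphonium bromide
Product: 15 (R,Z)-2-[(R)-5-bromo-6-methylhept-5-en-2-yl]-6-(tert-butyldimethylsilyloxy)-2-methylhex-3-en-1-yl benzoate, via phosphonium ylide 14 (not isolated)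
Conditions: 13, NaN(SiMe3)2, THF, −78 °C; then 12, −78 °C to rt
Reagents that add atoms: none
Why: A Wittig olefination with a non-stabilised ylide under lithium-free conditions should give the (Z)-alkene through the kinetic cis-oxaphosphetane, and α-quaternary aldehydes cannot enolise under the basic conditions.

Step 9
Reactants: 15 (R,Z)-2-[(R)-5-bromo-6-methylhept-5-en-2-yl]-6-(tert-butyldimethylsilyloxy)-2-methylhex-3-en-1-yl benzoate
Product: 16 (R,Z)-2-[(R)-5-bromo-6-methylhept-5-en-2-yl]-6-(tert-butyldimethylsilyloxy)-2-methylhex-3-en-1-ol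
Conditions: K2CO3 (0.2 equiv), MeOH, rt
Reagents that add atoms: none
Why: Base-catalysed transesterification removes the benzoate as methyl benzoate, while the silyl ether, the alkene and the alkenyl bromide are inert.

Step 10
Reactants: 16 (R,Z)-2-[(R)-5-bromo-6-methylhept-5-en-2-yl]-6-(tert-butyldimethylsilyloxy)-2-methylhex-3-en-1-ol; 17 isofraxidin (7-hydroxy-6,8-dimethoxy-2H-chromen-2-one)
Product: 18 7-{[(R,Z)-2-[(R)-5-bromo-6-methylhept-5-en-2-yl]-6-(tert-butyldimethylsilyloxy)-2-methylhex-3-en-1-yl]oxy}-6,8-dimethoxy-2H-chromen-2-one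
Conditions: PPh3, DIAD, THF (about 3 M), sonication, rt to 40 °C
Reagents that add atoms: none
Why: In this Mitsunobu etherification the acidic coumarin phenol displaces the oxyphosphonium group at a primary carbon that is no stereocentre, high concentration with sonication is the established remedy for neopentyl alcohols and ortho-substituted phenols, and the ether is made while the quaternary carbon is still acyclic and carries one flat sp2 substituent.

Step 11
Reactants: 18 7-{[(R,Z)-2-[(R)-5-bromo-6-methylhept-5-en-2-yl]-6-(tert-butyldimethylsilyloxy)-2-methylhex-3-en-1-yl]oxy}-6,8-dimethoxy-2H-chromen-2-one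
Product: 19 7-{[(R,Z)-2-[(R)-5-bromo-6-methylhept-5-en-2-yl]-6-hydroxy-2-methylhex-3-en-1-yl]oxy}-6,8-dimethoxy-2H-chromen-2-one
Conditions: HF·pyridine, pyridine, THF, 0 °C to rt
Reagents that add atoms: none
Why: Fluoride-driven cleavage of the primary silyl ether under buffered, non-basic conditions frees the homoallylic alcohol without opening the coumarin lactone.

Step 12
Reactants: 19 7-{[(R,Z)-2-[(R)-5-bromo-6-methylhept-5-en-2-yl]-6-hydroxy-2-methylhex-3-en-1-yl]oxy}-6,8-dimethoxy-2H-chromen-2-one
Product: 20 3-[(1R,2R,3R)-2-{[(6,8-dimethoxy-2-oxo-2H-chromen-7-yl)oxy]methyl}-2,3-dimethyl-6-(propan-2-ylidene)cyclohexyl]propanal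
Conditions: Pd2(dba)3 (5 mol %), 2-[5-(trifluoromethyl)pyridin-2-yl]-4,4-dimethyl-4,5-dihydrooxazole (15 mol %), AgOTf (1.1 equiv), NaHCO3 (2 equiv), 3 Å molecular sieves, DMA, 60 °C
Reagents that add atoms: none
Why: Proposed new method: zerovalent palladium inserts into the C–Br bond of the fully substituted bromoalkene, AgOTf removes bromide, the cationic alkenylpalladium adds syn across the tethered (Z)-alkene so that the former C–Br carbon (ring C3) bonds to the alkene carbon next to the quaternary centre (ring C2), and palladium then migrates by repeated β-hydride elimination and reinsertion over the two CH2 groups to the carbinol carbon, where loss of a proton releases aldehyde 20 and zerovalent palladium. The closest known reaction types are the intermolecular redox-relay Heck alkenylation of acyclic alkenols with alkenyl triflates under pyridine-oxazoline palladium catalysis and the classical 6-exo intramolecular Heck cyclisation of 2-bromo-1,7-dienes, and what is new is their merger in a carbocyclisation that starts from a tetrasubstituted alkenyl bromide made triflate-like by the silver salt. The cyclohexane closes in the 6-exo-trig mode, which the four-carbon tether favours over 7-endo because only the exo geometry lets the Pd–C bond and the alkene become coplanar, and which matches the known preference of alkenols for C–C bond formation at the alkene carbon remote from oxygen. The one new stereocentre, C2, is set by the substrate: insertion requires the C2–CH= bond to stand perpendicular to the plane of the alkenyl unit, that is pseudo-axial, which also avoids allylic 1,3-strain with the inner isopropylidene methyl group, and the only chair that keeps the C6 and C1 methyl groups equatorial (CH2OAr axial) then places the side chain trans to CH2OAr and cis to the C1 methyl group, whereas the other alkene face would need a syn-diaxial C6-methyl/side-chain pair. The step needs β-hydride elimination towards the chain and not towards the new allylic C2–H, which is secured because the quaternary C1 blocks migration inwards, the flanked C2–H bond is hard to bring syn-coplanar with palladium, the electron-poor cationic catalyst stays bound to the alkene during the walk, and the alcohol is an irreversible sink. The isopropylidene group enters intact from 7, so no double-bond regioisomer can arise at C3, and the aldehyde level that results is removed again in step 13.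

Step 13
Reactants: 20 3-[(1R,2R,3R)-2-{[(6,8-dimethoxy-2-oxo-2H-chromen-7-yl)oxy]methyl}-2,3-dimethyl-6-(propan-2-ylidene)cyclohexyl]propanal
Product: 21 7-{[(1R,2R,6R)-2-(3-hydroxypropyl)-1,6-dimethyl-3-(propan-2-ylidene)cyclohexyl]methoxy}-6,8-dimethoxy-2H-chromen-2-one (target)
Conditions: NaBH4, MeOH–THF, −20 to 0 °C
Reagents that add atoms: none
Why: Chemoselective borohydride reduction takes the unhindered aliphatic aldehyde far faster than the coumarin lactone or its conjugated double bond, and no stereocentre is touched.

## Compound list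

1 | (R)-but-3-en-2-ol | O[C@H](C)C=C | starting material
2 | (R)-but-3-en-2-yl methyl carbonate | COC(=O)O[C@H](C)C=C | intermediate
3 | dimethyl 2-methylmalonate | COC(=O)C(C)C(=O)OC | starting material
4 | sodium enolate of dimethyl 2-methylmalonate | [Na+].COC(=O)[C-](C)C(=O)OC | intermediate
5 | dimethyl 2-[(R)-but-3-en-2-yl]-2-methylmalonate | COC(=O)C(C)(C(=O)OC)[C@H](C)C=C | intermediate
6 | acetone | CC(C)=O | starting material
7 | 1,1-dibromo-2-methylprop-1-ene | CC(C)=C(Br)Br | intermediate
8 | dimethyl 2-[(R)-4-(9-borabicyclo[3.3.1]nonan-9-yl)butan-2-yl]-2-methylmalonate | COC(=O)C(C)(C(=O)OC)[C@H](C)CCB1C2CCCC1CCC2 | intermediate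
9 | dimethyl 2-[(R)-5-bromo-6-methylhept-5-en-2-yl]-2-methylmalonate | COC(=O)C(C)(C(=O)OC)[C@H](C)CCC(Br)=C(C)C | intermediate
10 | 2-[(R)-5-bromo-6-methylhept-5-en-2-yl]-2-methylpropane-1,3-diol | OCC(C)(CO)[C@H](C)CCC(Br)=C(C)C | intermediate
11 | (R)-2-[(R)-5-bromo-6-methylhept-5-en-2-yl]-3-hydroxy-2-methylpropyl benzoate | O=C(OC[C@](CO)(C)[C@H](C)CCC(Br)=C(C)C)c1ccccc1 | intermediate
12 | (S)-2-[(R)-5-bromo-6-methylhept-5-en-2-yl]-2-methyl-3-oxopropyl benzoate | O=C(OC[C@](C=O)(C)[C@H](C)CCC(Br)=C(C)C)c1ccccc1 | intermediate
13 | [3-(tert-butyldimethylsilyloxy)propyl]triphenylphosphonium bromide | CC(C)(C)[Si](C)(C)OCCC[P+](c1ccccc1)(c1ccccc1)c1ccccc1.[Br-] | starting material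
14 | [3-(tert-butyldimethylsilyloxy)propylidene]triphenylphosphorane | CC(C)(C)[Si](C)(C)OCCC=P(c1ccccc1)(c1ccccc1)c1ccccc1 | intermediate
15 | (R,Z)-2-[(R)-5-bromo-6-methylhept-5-en-2-yl]-6-(tert-butyldimethylsilyloxy)-2-methylhex-3-en-1-yl benzoate | O=C(OC[C@](/C=C\CCO[Si](C)(C)C(C)(C)C)(C)[C@H](C)CCC(Br)=C(C)C)c1ccccc1 | intermediate
16 | (R,Z)-2-[(R)-5-bromo-6-methylhept-5-en-2-yl]-6-(tert-butyldimethylsilyloxy)-2-methylhex-3-en-1-ol | OC[C@](/C=C\CCO[Si](C)(C)C(C)(C)C)(C)[C@H](C)CCC(Br)=C(C)C | intermediate
17 | isofraxidin (7-hydroxy-6,8-dimethoxy-2H-chromen-2-one) | COc1cc2ccc(=O)oc2c(OC)c1O | starting material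
18 | 7-{[(R,Z)-2-[(R)-5-bromo-6-methylhept-5-en-2-yl]-6-(tert-butyldimethylsilyloxy)-2-methylhex-3-en-1-yl]oxy}-6,8-dimethoxy-2H-chromen-2-one | COc1cc2ccc(=O)oc2c(OC)c1OC[C@](/C=C\CCO[Si](C)(C)C(C)(C)C)(C)[C@H](C)CCC(Br)=C(C)C | intermediate
19 | 7-{[(R,Z)-2-[(R)-5-bromo-6-methylhept-5-en-2-yl]-6-hydroxy-2-methylhex-3-en-1-yl]oxy}-6,8-dimethoxy-2H-chromen-2-one | COc1cc2ccc(=O)oc2c(OC)c1OC[C@](/C=C\CCO)(C)[C@H](C)CCC(Br)=C(C)C | intermediate
20 | 3-[(1R,2R,3R)-2-{[(6,8-dimethoxy-2-oxo-2H-chromen-7-yl)oxy]methyl}-2,3-dimethyl-6-(propan-2-ylidene)cyclohexyl]propanal | COc1cc2ccc(=O)oc2c(OC)c1OC[C@]1(C)[C@H](C)CCC(=C(C)C)[C@H]1CCC=O | intermediate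
21 | 7-{[(1R,2R,6R)-2-(3-hydroxypropyl)-1,6-dimethyl-3-(propan-2-ylidene)cyclohexyl]methoxy}-6,8-dimethoxy-2H-chromen-2-one | COc1cc2ccc(=O)oc2c(OC)c1OC[C@]1(C)[C@H](C)CCC(=C(C)C)[C@H]1CCCO | target

## Step count and risks

Total step count: 13. Longest linear sequence: 12 steps (steps 1, 2 and 4 to 13); step 3 is a one-step side branch.

**1. Step 12.**
- Oxidative addition of the hindered tetrasubstituted C–Br bond to nitrogen-ligated zerovalent palladium may be slow.
- The palladium hydride may leave the chain before the carbinol is reached, which would give alkene positional isomers.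
- β-Hydride elimination towards the ring would erase the new stereocentre.
- Fallback (known chemistry, a tin hydride vinyl radical cyclisation): it sets out from 18 and returns at 21. Slow addition of Bu3SnH with AIBN in benzene at 80 °C should turn the C–Br bond into a vinyl radical. This radical closes the same bond 6-exo-trig under the same allylic-strain control, and hydrogen transfer then saturates the chain to give the tert-butyldimethylsilyl ether of the target F1. HF·pyridine in THF then frees 21, so steps 11 to 13 are replaced.

**2. Step 10.**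
- The SN2 displacement at the neopentyl carbon by a phenol flanked by two methoxy groups may be so slow that the activated alcohol is consumed by alkylation of the hydrazide or by participation of the neighbouring alkene.
- Fallback (Williamson disconnection instead of redox condensation): it sets out from 16 and returns at 18. Tf2O and 2,6-lutidine in CH2Cl2 at −78 °C should give the neopentyl triflate F2. This is displaced by the caesium phenoxide of 17 (Cs2CO3, DMF, 50 °C).

**3. Step 6.**
- The catalyst may discriminate poorly between the two hydroxymethyl groups if it is mismatched with the neighbouring stereocentre.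
- Double benzoylation and 1,3-acyl migration may erode the diastereomer ratio.
- Fallback (stereodifferentiation moved to the diester and done by an enzyme): it sets out from 9 and returns at 16.
  - Pig liver esterase in pH 7 phosphate buffer with DMSO should hydrolyse one ester group to the malonic half-ester F3.
  - BH3·SMe2 reduces only the acid, giving the hydroxy ester F4.
  - Dess–Martin oxidation gives the formyl ester F5.
  - A Wittig reaction with ylide 14 gives the (Z)-alkenyl ester F6.
  - i-Bu2AlH in CH2Cl2 at −78 to 0 °C reduces the ester to 16.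

Further compounds
F1 | step 12 | 7-{[(1R,2R,6R)-2-[3-(tert-butyldimethylsilyloxy)propyl]-1,6-dimethyl-3-(propan-2-ylidene)cyclohexyl]methoxy}-6,8-dimethoxy-2H-chromen-2-one | COc1cc2ccc(=O)oc2c(OC)c1OC[C@]1(C)[C@H](C)CCC(=C(C)C)[C@H]1CCCO[Si](C)(C)C(C)(C)C
F2 | step 10 | (R,Z)-2-[(R)-5-bromo-6-methylhept-5-en-2-yl]-6-(tert-butyldimethylsilyloxy)-2-methylhex-3-en-1-yl trifluoromethanesulfonate | O=S(=O)(OC[C@](/C=C\CCO[Si](C)(C)C(C)(C)C)(C)[C@H](C)CCC(Br)=C(C)C)C(F)(F)F
F3 | step 6 | (R)-2-[(R)-5-bromo-6-methylhept-5-en-2-yl]-3-methoxy-2-methyl-3-oxopropanoic acid | COC(=O)[C@](C(=O)O)(C)[C@H](C)CCC(Br)=C(C)C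
F4 | step 6 | methyl (R)-2-[(R)-5-bromo-6-methylhept-5-en-2-yl]-3-hydroxy-2-methylpropanoate | COC(=O)[C@](CO)(C)[C@H](C)CCC(Br)=C(C)C
F5 | step 6 | methyl (R)-2-[(R)-5-bromo-6-methylhept-5-en-2-yl]-2-methyl-3-oxopropanoate | COC(=O)[C@](C=O)(C)[C@H](C)CCC(Br)=C(C)C
F6 | step 6 | methyl (R,Z)-2-[(R)-5-bromo-6-methylhept-5-en-2-yl]-6-(tert-butyldimethylsilyloxy)-2-methylhex-3-enoate | COC(=O)[C@](/C=C\CCO[Si](C)(C)C(C)(C)C)(C)[C@H](C)CCC(Br)=C(C)C
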